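**Strategy.** Prephytoene alcohol is cut at the two CH2–CH2 bonds that join C1 of a (2E,6E)-farnesyl unit to the methylene on ring carbon C2 of the cyclopropane and to the allylic methylene of the propenyl arm on C3. In one flask, two lithiated farnesyl phenyl sulfone anions displace the cyclopropylmethyl bromide and the allylic bromide of a C10 cyclopropane dibromide. That dibromide already holds all three ring stereocentres, the E ring-side alkene and the silyl-protected C1 hydroxymethyl group. The step adds thirty carbons, four E alkenes and two isopropylidene ends without closing a ring; sulfone removal and desilylation finish the synthesis.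

Key step: step 12

Ring numbering used throughout: C1 carries CH2OH, C2 is the quaternary carbon, C3 carries the alkenyl arm. The target is (1R,2R,3R): CH2OH is trans to the C3 arm and to the C2 chain, and cis to the C2 methyl group.

Assumption: the facial sense known for dirhodium carboxamidate catalysts with allylic diazoacetates (4S or 5S ligands give the (1R,5S) parent lactone) is taken to hold for the (E)-disubstituted diazopropionate 5. On that basis the 4R catalyst, made from D-asparagine like its 4S antipode from L-asparagine, is specified for lactone 6. If the sense were reversed, the 4S catalyst would be used with no other change.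

**Route**

Step 1
Reactants: 1 (E)-but-2-ene-1,4-diol
Product: 2 (E)-4-[(tert-butyldiphenylsilyl)oxy]but-2-en-1-ol
Conditions: NaH (1.0 equiv), THF, 0 °C to rt; then t-BuPh2SiCl (1.0 equiv), rt
Reagents that add atoms: tert-butyl(chloro)diphenylsilane, CC(C)(C)[Si](Cl)(c1ccccc1)c1ccccc1
Why: O-silylation of a symmetrical diol through its sparingly soluble monosodium alkoxide should stop after one hydroxyl, and the robust silyl ether is meant to last until the final step.

Step 2
Reactants: 2 (E)-4-[(tert-butyldiphenylsilyl)oxy]but-2-en-1-ol; 3 ethyl 2-methyl-3-oxobutanoate (1.5 equiv)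
Product: 4 (E)-4-[(tert-butyldiphenylsilyl)oxy]but-2-en-1-yl 2-methyl-3-oxobutanoate
Conditions: DMAP (0.3 equiv), toluene, reflux, ethanol removed over 4 Å molecular sieves
Reagents that add atoms: none
Why: DMAP-catalysed transesterification of a β-keto ester that keeps one α-hydrogen, driven by removal of ethanol, should move the 2-methylacetoacetyl group onto the primary allylic alcohol without touching the silyl ether.

Step 3
Reactants: 4 (E)-4-[(tert-butyldiphenylsilyl)oxy]but-2-en-1-yl 2-methyl-3-oxobutanoate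
Product: 5 (E)-4-[(tert-butyldiphenylsilyl)oxy]but-2-en-1-yl 2-diazopropanoate
Conditions: 4-acetamidobenzenesulfonyl azide (1.3 equiv), DBU (1.5 equiv), MeCN, 0 °C to rt
Reagents that add atoms: 4-acetamidobenzenesulfonyl azide, CC(=O)Nc1ccc(cc1)S(=O)(=O)N=[N+]=[N-]
Why: Deacylative Regitz diazo transfer to an α-substituted β-keto ester, in which the triazoline adduct loses the acetyl group as the N-acetylsulfonamide and leaves the α-diazopropionate.

Step 4
Reactants: 5 (E)-4-[(tert-butyldiphenylsilyl)oxy]but-2-en-1-yl 2-diazopropanoate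
Product: 6 (1R,5R,6R)-6-{[(tert-butyldiphenylsilyl)oxy]methyl}-1-methyl-3-oxabicyclo[3.1.0]hexan-2-one
Conditions: Rh2(4R-MPPIM)4 (1 mol %; MPPIM = methyl 2-oxo-1-(3-phenylpropanoyl)imidazolidine-4-carboxylate), CH2Cl2, reflux, 5 added over 10 h by syringe pump
Reagents that add atoms: none
Why: Catalytic asymmetric intramolecular cyclopropanation of an allylic diazopropionate by a chiral dirhodium carboxamidate, in which the carbene carbon becomes the methyl-bearing quaternary ring carbon, the five-membered lactone forces the carbonyl and the CH2O arm cis, the E alkene is transferred stereospecifically so that the silyloxymethyl group ends up exo and trans to both lactone carbons, and the ligand selects the alkene face and with it the absolute configuration.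

Step 5
Reactants: 6 (1R,5R,6R)-6-{[(tert-butyldiphenylsilyl)oxy]methyl}-1-methyl-3-oxabicyclo[3.1.0]hexan-2-one
Product: 7 (1R,2R,3R)-2-{[(tert-butyldiphenylsilyl)oxy]methyl}-3-(hydroxymethyl)-N-methoxy-N,1-dimethylcyclopropane-1-carboxamide
Conditions: MeNH(OMe)·HCl (3 equiv), AlMe3 (3 equiv), CH2Cl2, 0 °C to rt; crude product taken on at once
Reagents that add atoms: N,O-dimethylhydroxylamine hydrochloride, CNOC.Cl
Why: Aluminium amide aminolysis of the lactone should give the Weinreb amide and free the primary alcohol on the neighbouring ring carbon without touching a stereocentre, and immediate use forestalls relactonisation.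

Step 6
Reactants: 7 (1R,2R,3R)-2-{[(tert-butyldiphenylsilyl)oxy]methyl}-3-(hydroxymethyl)-N-methoxy-N,1-dimethylcyclopropane-1-carboxamide
Product: 8 (1S,2R,3R)-2-{[(tert-butyldiphenylsilyl)oxy]methyl}-3-formyl-N-methoxy-N,1-dimethylcyclopropane-1-carboxamide
Conditions: Dess–Martin periodinane (1.3 equiv), pyridine, CH2Cl2, 0 °C to rt
Reagents that add atoms: none
Why: Dess–Martin oxidation of a primary alcohol under buffered, non-epimerising conditions should give the cyclopropanecarbaldehyde and removes the hydroxyl that could re-close the lactone.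

Step 7
Reactants: 8 (1S,2R,3R)-2-{[(tert-butyldiphenylsilyl)oxy]methyl}-3-formyl-N-methoxy-N,1-dimethylcyclopropane-1-carboxamide; 9 ethyl 2-(triphenylphosphoranylidene)propanoate (1.5 equiv)
Product: 10 ethyl (2E)-3-[(1R,2R,3R)-3-{[(tert-butyldiphenylsilyl)oxy]methyl}-2-[methoxy(methyl)carbamoyl]-2-methylcyclopropyl]-2-methylprop-2-enoate
Conditions: toluene, 60 °C
Reagents that add atoms: none
Why: Wittig reaction of a stabilised α-branched ylide under neutral conditions should give the trisubstituted (E)-enoate, with the ester trans to the ring, at no risk to the ring stereocentres.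

Step 8
Reactants: 10 ethyl (2E)-3-[(1R,2R,3R)-3-{[(tert-butyldiphenylsilyl)oxy]methyl}-2-[methoxy(methyl)carbamoyl]-2-methylcyclopropyl]-2-methylprop-2-enoate
Product: 12 (2E)-3-[(1R,2R,3R)-3-{[(tert-butyldiphenylsilyl)oxy]methyl}-2-(hydroxymethyl)-2-methylcyclopropyl]-2-methylprop-2-en-1-ol, via hydroxy aldehyde 11 (not isolated)
Conditions: i-Bu2AlH (5 equiv), CH2Cl2, −78 to −40 °C; then MeOH and NaBH4, −40 to 0 °C; aqueous KNaC4H4O6 work-up
Reagents that add atoms: none
Why: Hydride reduction in which i-Bu2AlH takes the enoate to the allylic alcohol by 1,2-reduction and the Weinreb amide to a stable aluminium hemiaminal, and the aldehyde released on methanolysis is reduced at once by borohydride so that a formyl group cis to the alkenyl arm has no time for retro-Claisen ring expansion.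

Step 9
Reactants: 12 (2E)-3-[(1R,2R,3R)-3-{[(tert-butyldiphenylsilyl)oxy]methyl}-2-(hydroxymethyl)-2-methylcyclopropyl]-2-methylprop-2-en-1-ol
Product: 13 tert-butyl({(1R,2R,3R)-2-(bromomethyl)-3-[(1E)-3-bromo-2-methylprop-1-en-1-yl]-2-methylcyclopropyl}methoxy)diphenylsilane
Conditions: CBr4 (2.6 equiv), PPh3 (2.8 equiv), 2,6-lutidine (0.5 equiv), CH2Cl2, −20 to 0 °C; pentane trituration, filtration through Et3N-deactivated silica, used the same day
Reagents that add atoms: carbon tetrabromide, BrC(Br)(Br)Br
Why: Appel reaction in which both primary alcohols are displaced by bromide through alkoxyphosphonium ion pairs under neutral, weakly ionising conditions, which should keep the allylic position unrearranged and the cyclopropylmethyl position from ring opening.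

Step 10
Reactants: 14 (2E,6E)-farnesol
Product: 15 (2E,6E)-farnesyl bromide
Conditions: PBr3 (0.4 equiv), Et2O, −10 to 0 °C
Reagents that add atoms: phosphorus tribromide, BrP(Br)Br
Why: Bromination of a primary allylic alcohol with PBr3 at low temperature should proceed without allylic transposition or loss of the 2E geometry.

Step 11
Reactants: 15 (2E,6E)-farnesyl bromide
Product: 16 (2E,6E)-farnesyl phenyl sulfone
Conditions: PhSO2Na (1.5 equiv), DMF, rt
Reagents that add atoms: sodium benzenesulfinate, [Na+].[O-]S(=O)c1ccccc1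
Why: S-alkylation of the ambident sulfinate by a primary allylic bromide in a dipolar aprotic solvent (SN2) should give the allylic sulfone with all alkene geometries intact.

Step 12
Reactants: 13 tert-butyl({(1R,2R,3R)-2-(bromomethyl)-3-[(1E)-3-bromo-2-methylprop-1-en-1-yl]-2-methylcyclopropyl}methoxy)diphenylsilane; 16 (2E,6E)-farnesyl phenyl sulfone (3.0 equiv)
Product: 19 bis-sulfone tert-butyl({(1R,2R,3R)-2-methyl-3-[(1E,5E,9E)-2,6,10,14-tetramethyl-4-(phenylsulfonyl)pentadeca-1,5,9,13-tetraen-1-yl]-2-[(3E,7E)-4,8,12-trimethyl-2-(phenylsulfonyl)trideca-3,7,11-trien-1-yl]cyclopropyl}methoxy)diphenylsilane, via lithiated farnesyl phenyl sulfone 17 (not isolated), via monoalkylated cyclopropylmethyl bromide 18 (not isolated)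
Conditions: 16, n-BuLi (2.9 equiv), THF–DMPU (5:1), −78 °C, 30 min; 13 in THF, −78 °C, 1 h, then −78 to 0 °C (rt if needed)
Reagents that add atoms: none
Why: Proposed new method: each α-lithiated allylic sulfone attacks a bromide-bearing CH2 by direct SN2 through its sulfonyl-bearing carbon, first the allylic bromide of the C3 arm at −78 °C and then, on warming, the slower neopentyl-like cyclopropylmethyl bromide on C2, whose ring-tied β-carbons leave the backside open and which has no β-hydrogen to eliminate. The closest known reaction type is the alkylation of allylic sulfone carbanions with allylic and primary alkyl halides used for terpenoid chain couplings; what is unproven is the second displacement at a 1-methyl-2-alkenylcyclopropylmethyl bromide in the same flask. No ring is closed, and intramolecular alkylation of the first-formed sulfone is excluded because it would put the E alkene of the arm into a seven-membered ring. Two stereogenic sulfone-bearing carbons are formed without control and are deleted in step 13, while the three ring stereocentres are not touched. The step needs α- rather than γ-alkylation of the allyl anion (secured by charge localisation next to sulfur), SN2 rather than SN2′ at the arm (a primary carbon against a ring-substituted γ-carbon) and substitution without ionisation or ring opening at the cyclopropylmethyl site (ether solvent with DMPU, low temperature and an excess of a soft, strongly nucleophilic anion).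

Step 13
Reactants: 19 bis-sulfone
Product: 20 tert-butyl({(1R,2R,3R)-2-methyl-3-[(1E,5E,9E)-2,6,10,14-tetramethylpentadeca-1,5,9,13-tetraen-1-yl]-2-[(3E,7E)-4,8,12-trimethyltrideca-3,7,11-trien-1-yl]cyclopropyl}methoxy)diphenylsilane
Conditions: PdCl2(dppp) (10 mol %; dppp = 1,3-bis(diphenylphosphino)propane), LiBHEt3 (6 equiv), THF, 0 °C to rt
Reagents that add atoms: none
Why: Palladium-catalysed reductive desulfonylation of allylic sulfones, in which zerovalent palladium formed in the flask ionises each allylic C–S bond and hydride is delivered to the less substituted allyl terminus, so each trisubstituted alkene should stay in place with its E geometry while both uncontrolled stereocentres vanish and the silyl ether and the unactivated vinylcyclopropane are left alone.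

Step 14
Reactants: 20 silyl ether of the target
Product: 21 [(1R,2R,3R)-2-methyl-3-[(1E,5E,9E)-2,6,10,14-tetramethylpentadeca-1,5,9,13-tetraen-1-yl]-2-[(3E,7E)-4,8,12-trimethyltrideca-3,7,11-trien-1-yl]cyclopropyl]methanol (prephytoene alcohol, CNP0362450.1)
Conditions: Bu4NF (1.5 equiv), THF, rt
Reagents that add atoms: none
Why: Fluoride-induced cleavage of the silyl ether under basic, non-ionising conditions should free the cyclopropylmethanol, which would not tolerate acid.

**Compound list**

1 | (E)-but-2-ene-1,4-diol | OC/C=C/CO | starting material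
2 | (E)-4-[(tert-butyldiphenylsilyl)oxy]but-2-en-1-ol | OC/C=C/CO[Si](c1ccccc1)(c1ccccc1)C(C)(C)C | intermediate
3 | ethyl 2-methyl-3-oxobutanoate (ethyl 2-methylacetoacetate, racemic) | CCOC(=O)C(C)C(C)=O | starting material
4 | (E)-4-[(tert-butyldiphenylsilyl)oxy]but-2-en-1-yl 2-methyl-3-oxobutanoate (racemic at the acyl α-carbon) | CC(=O)C(C)C(=O)OC/C=C/CO[Si](c1ccccc1)(c1ccccc1)C(C)(C)C | intermediate
5 | (E)-4-[(tert-butyldiphenylsilyl)oxy]but-2-en-1-yl 2-diazopropanoate | CC(=[N+]=[N-])C(=O)OC/C=C/CO[Si](c1ccccc1)(c1ccccc1)C(C)(C)C | intermediate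
6 | (1R,5R,6R)-6-{[(tert-butyldiphenylsilyl)oxy]methyl}-1-methyl-3-oxabicyclo[3.1.0]hexan-2-one | O=C1OC[C@@H]2[C@@H](CO[Si](c3ccccc3)(c3ccccc3)C(C)(C)C)[C@]12C | intermediate
7 | (1R,2R,3R)-2-{[(tert-butyldiphenylsilyl)oxy]methyl}-3-(hydroxymethyl)-N-methoxy-N,1-dimethylcyclopropane-1-carboxamide | OC[C@@H]1[C@@H](CO[Si](c2ccccc2)(c2ccccc2)C(C)(C)C)[C@]1(C)C(=O)N(C)OC | intermediate
8 | (1S,2R,3R)-2-{[(tert-butyldiphenylsilyl)oxy]methyl}-3-formyl-N-methoxy-N,1-dimethylcyclopropane-1-carboxamide | O=C[C@@H]1[C@@H](CO[Si](c2ccccc2)(c2ccccc2)C(C)(C)C)[C@]1(C)C(=O)N(C)OC | intermediate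
9 | ethyl 2-(triphenylphosphoranylidene)propanoate | CCOC(=O)C(C)=P(c1ccccc1)(c1ccccc1)c1ccccc1 | starting material
10 | ethyl (2E)-3-[(1R,2R,3R)-3-{[(tert-butyldiphenylsilyl)oxy]methyl}-2-[methoxy(methyl)carbamoyl]-2-methylcyclopropyl]-2-methylprop-2-enoate | CCOC(=O)/C(C)=C/[C@@H]1[C@@H](CO[Si](c2ccccc2)(c2ccccc2)C(C)(C)C)[C@]1(C)C(=O)N(C)OC | intermediate
11 | (1R,2R,3R)-2-{[(tert-butyldiphenylsilyl)oxy]methyl}-3-[(1E)-3-hydroxy-2-methylprop-1-en-1-yl]-1-methylcyclopropane-1-carbaldehyde (not isolated) | OC/C(C)=C/[C@@H]1[C@@H](CO[Si](c2ccccc2)(c2ccccc2)C(C)(C)C)[C@]1(C)C=O | intermediate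
12 | (2E)-3-[(1R,2R,3R)-3-{[(tert-butyldiphenylsilyl)oxy]methyl}-2-(hydroxymethyl)-2-methylcyclopropyl]-2-methylprop-2-en-1-ol | OC/C(C)=C/[C@@H]1[C@@H](CO[Si](c2ccccc2)(c2ccccc2)C(C)(C)C)[C@]1(C)CO | intermediate
13 | tert-butyl({(1R,2R,3R)-2-(bromomethyl)-3-[(1E)-3-bromo-2-methylprop-1-en-1-yl]-2-methylcyclopropyl}methoxy)diphenylsilane; CH2Br on C2 is cis to the C3 arm and trans to CH2OSi | BrC/C(C)=C/[C@@H]1[C@@H](CO[Si](c2ccccc2)(c2ccccc2)C(C)(C)C)[C@]1(C)CBr | intermediate
14 | (2E,6E)-farnesol | CC(C)=CCC/C(C)=C/CC/C(C)=C/CO | starting material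
15 | (2E,6E)-farnesyl bromide | CC(C)=CCC/C(C)=C/CC/C(C)=C/CBr | intermediate
16 | (2E,6E)-farnesyl phenyl sulfone | CC(C)=CCC/C(C)=C/CC/C(C)=C/CS(=O)(=O)c1ccccc1 | intermediate
17 | α-lithiated (2E,6E)-farnesyl phenyl sulfone (not isolated) | [Li+].CC(C)=CCC/C(C)=C/CC/C(C)=C/[CH-]S(=O)(=O)c1ccccc1 | intermediate
18 | tert-butyl({(1R,2R,3R)-2-(bromomethyl)-2-methyl-3-[(1E,5E,9E)-2,6,10,14-tetramethyl-4-(phenylsulfonyl)pentadeca-1,5,9,13-tetraen-1-yl]cyclopropyl}methoxy)diphenylsilane, both epimers at the sulfone carbon (not isolated) | CC(C)=CCC/C(C)=C/CC/C(C)=C/C(S(=O)(=O)c2ccccc2)C/C(C)=C/[C@@H]1[C@@H](CO[Si](c3ccccc3)(c3ccccc3)C(C)(C)C)[C@]1(C)CBr | intermediate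
19 | tert-butyl({(1R,2R,3R)-2-methyl-3-[(1E,5E,9E)-2,6,10,14-tetramethyl-4-(phenylsulfonyl)pentadeca-1,5,9,13-tetraen-1-yl]-2-[(3E,7E)-4,8,12-trimethyl-2-(phenylsulfonyl)trideca-3,7,11-trien-1-yl]cyclopropyl}methoxy)diphenylsilane, mixture of epimers at the two sulfone carbons | CC(C)=CCC/C(C)=C/CC/C(C)=C/C(S(=O)(=O)c2ccccc2)C/C(C)=C/[C@@H]1[C@@H](CO[Si](c3ccccc3)(c3ccccc3)C(C)(C)C)[C@]1(C)CC(S(=O)(=O)c4ccccc4)/C=C(\C)CC/C=C(\C)CCC=C(C)C | intermediate
20 | tert-butyl({(1R,2R,3R)-2-methyl-3-[(1E,5E,9E)-2,6,10,14-tetramethylpentadeca-1,5,9,13-tetraen-1-yl]-2-[(3E,7E)-4,8,12-trimethyltrideca-3,7,11-trien-1-yl]cyclopropyl}methoxy)diphenylsilane | CC(C)=CCC/C(C)=C/CC/C(C)=C/CC/C(C)=C/[C@@H]1[C@@H](CO[Si](c2ccccc2)(c2ccccc2)C(C)(C)C)[C@]1(C)CC/C=C(\C)CC/C=C(\C)CCC=C(C)C | intermediate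
21 | [(1R,2R,3R)-2-methyl-3-[(1E,5E,9E)-2,6,10,14-tetramethylpentadeca-1,5,9,13-tetraen-1-yl]-2-[(3E,7E)-4,8,12-trimethyltrideca-3,7,11-trien-1-yl]cyclopropyl]methanol | CC(C)=CCC/C(C)=C/CC/C(C)=C/CC/C(C)=C/[C@@H]1[C@@H](CO)[C@]1(C)CC/C=C(\C)CC/C=C(\C)CCC=C(C)C | target

**Step count.** Total: 14 steps. Longest linear sequence: 12 steps (steps 1–9, then 12–14); the sulfone branch is steps 10–11.

**Steps most likely to fail**

Step 12 (Proposed new method). The second displacement may stall at the hindered cyclopropylmethyl carbon, or the warming it needs may let that bromide ionise or take up an electron so that the three-membered ring opens. Proton transfer to the excess anion followed by double alkylation is a lesser risk.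

The fallback replaces the C2 displacement by a B-alkyl Suzuki–Miyaura coupling and makes no cyclopropylmethyl halide. It sets out from hydroxy aldehyde 11, taken from step 8 by a cold aqueous work-up before any borohydride is added, and returns at silyl ether 20.
- Methylenation of 11 (Ph3P=CH2, THF, −78 to 0 °C) would give the vinylcyclopropane allylic alcohol F1.
- Appel bromination of F1 touches only the allylic alcohol and would give the allylic bromide F2.
- One equivalent of 17 alkylates F2, which is the well-precedented allylic half of step 12, to give the monosulfone F3.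
- PdCl2(dppp) and LiBHEt3 remove the sulfone to give the C2-vinyl silyl ether F4, in which the C3 arm is complete.
- For the coupling partner, commercial (5E)-geranylacetone would be converted through its kinetic enol diethyl phosphate F5 (LiN(i-Pr)2, ClP(O)(OEt)2, THF, −78 °C) into the terminal alkyne F6 (LiN(i-Pr)2, −78 °C to rt).
- Zirconium-catalysed carboalumination of F6 (AlMe3, Cp2ZrCl2, then I2) would give the (1E,5E)-vinyl iodide F7.
- 9-BBN adds only to the monosubstituted vinyl group of F4 to give the B-alkyl borane F8, which is coupled with F7 (PdCl2(dppf), AsPh3, Cs2CO3, DMF–THF–H2O, rt; dppf = 1,1′-bis(diphenylphosphino)ferrocene) to give 20.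

The fully substituted terminus of the C3 alkene places one substituent inside the boat transition state, which should hold back Cope rearrangement of the cis-divinylcyclopropanes F1 to F4 at these temperatures.

Step 9. The activated cyclopropylmethyl oxygen, helped by the cis alkenyl group on C3, may ionise during the deoxybromination and lead to ring-opened or ring-expanded bromides. The dibromide may also decompose on silica or on standing.

The fallback forms the leaving group on oxygen at low temperature and couples stepwise. It sets out from diol 12 and returns at bis-sulfone 19.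
- Corey–Kim bromination (N-bromosuccinimide, Me2S, CH2Cl2, −20 to 0 °C) converts only the allylic alcohol and would give the bromo alcohol F9.
- Anion 17 (2.1 equiv, THF, −78 °C) alkylates the allylic bromide to give the hydroxy monosulfone F10.
- Tf2O and 2,6-lutidine in CH2Cl2 at −78 °C would give the cyclopropylmethyl triflate F11.
- F11 is transferred cold into an excess of 17 in THF at −78 °C to give 19; alkylation of sulfone carbanions by primary and neopentyl-type triflates at low temperature is established chemistry.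

Step 4. The catalyst may not discriminate the alkene faces well enough for a single-enantiomer target with an (E)-disubstituted diazopropionate, and 1,2-hydride shift of the methyl carbene to the acrylate may compete.

The fallback is a resolution. It sets out from diazo ester 5 and returns at lactone 6.
- The achiral carboxamidate Rh2(acam)4 (dirhodium tetraacetamidate, Rh2(NHCOCH3)4) in refluxing CH2Cl2 would give the racemic lactone F12 with the same relative configuration.
- Aminolysis with (S)-1-phenylethylamine and AlMe3 gives two diastereomeric hydroxy amides, which are separated by chromatography or crystallisation.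
- The diastereomer with the ring configuration of 7, the hydroxy amide F13, is relactonised with catalytic p-toluenesulfonic acid in toluene at 60 °C to give enantiopure 6.

**Further compounds**

F1 | step 12 | (2E)-3-[(1R,2R,3R)-3-{[(tert-butyldiphenylsilyl)oxy]methyl}-2-ethenyl-2-methylcyclopropyl]-2-methylprop-2-en-1-ol | OC/C(C)=C/[C@@H]1[C@@H](CO[Si](c2ccccc2)(c2ccccc2)C(C)(C)C)[C@]1(C)C=C
F2 | step 12 | tert-butyl({(1R,2R,3R)-3-[(1E)-3-bromo-2-methylprop-1-en-1-yl]-2-ethenyl-2-methylcyclopropyl}methoxy)diphenylsilane | BrC/C(C)=C/[C@@H]1[C@@H](CO[Si](c2ccccc2)(c2ccccc2)C(C)(C)C)[C@]1(C)C=C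
F3 | step 12 | tert-butyl({(1R,2R,3R)-2-ethenyl-2-methyl-3-[(1E,5E,9E)-2,6,10,14-tetramethyl-4-(phenylsulfonyl)pentadeca-1,5,9,13-tetraen-1-yl]cyclopropyl}methoxy)diphenylsilane, both sulfone epimers | CC(C)=CCC/C(C)=C/CC/C(C)=C/C(S(=O)(=O)c2ccccc2)C/C(C)=C/[C@@H]1[C@@H](CO[Si](c3ccccc3)(c3ccccc3)C(C)(C)C)[C@]1(C)C=C
F4 | step 12 | tert-butyl({(1R,2R,3R)-2-ethenyl-2-methyl-3-[(1E,5E,9E)-2,6,10,14-tetramethylpentadeca-1,5,9,13-tetraen-1-yl]cyclopropyl}methoxy)diphenylsilane | CC(C)=CCC/C(C)=C/CC/C(C)=C/CC/C(C)=C/[C@@H]1[C@@H](CO[Si](c2ccccc2)(c2ccccc2)C(C)(C)C)[C@]1(C)C=C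
F5 | step 12 | diethyl (5E)-6,10-dimethylundeca-1,5,9-trien-2-yl phosphate | C=C(CC/C=C(\C)CCC=C(C)C)OP(=O)(OCC)OCC
F6 | step 12 | (5E)-6,10-dimethylundeca-5,9-dien-1-yne | C#CCC/C=C(\C)CCC=C(C)C
F7 | step 12 | (1E,5E)-1-iodo-2,6,10-trimethylundeca-1,5,9-triene | I/C=C(\C)CC/C=C(\C)CCC=C(C)C
F8 | step 12 | 9-(2-{(1R,2R,3R)-2-{[(tert-butyldiphenylsilyl)oxy]methyl}-1-methyl-3-[(1E,5E,9E)-2,6,10,14-tetramethylpentadeca-1,5,9,13-tetraen-1-yl]cyclopropyl}ethyl)-9-borabicyclo[3.3.1]nonane, not isolated | CC(C)=CCC/C(C)=C/CC/C(C)=C/CC/C(C)=C/[C@@H]1[C@@H](CO[Si](c2ccccc2)(c2ccccc2)C(C)(C)C)[C@]1(C)CCB1C2CCCC1CCC2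
F9 | step 9 | {(1R,2R,3R)-3-[(1E)-3-bromo-2-methylprop-1-en-1-yl]-2-{[(tert-butyldiphenylsilyl)oxy]methyl}-1-methylcyclopropyl}methanol | BrC/C(C)=C/[C@@H]1[C@@H](CO[Si](c2ccccc2)(c2ccccc2)C(C)(C)C)[C@]1(C)CO
F10 | step 9 | {(1R,2R,3R)-2-{[(tert-butyldiphenylsilyl)oxy]methyl}-1-methyl-3-[(1E,5E,9E)-2,6,10,14-tetramethyl-4-(phenylsulfonyl)pentadeca-1,5,9,13-tetraen-1-yl]cyclopropyl}methanol, both sulfone epimers | CC(C)=CCC/C(C)=C/CC/C(C)=C/C(S(=O)(=O)c2ccccc2)C/C(C)=C/[C@@H]1[C@@H](CO[Si](c3ccccc3)(c3ccccc3)C(C)(C)C)[C@]1(C)CO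
F11 | step 9 | trifluoromethanesulfonate ester of F10, not isolated | CC(C)=CCC/C(C)=C/CC/C(C)=C/C(S(=O)(=O)c2ccccc2)C/C(C)=C/[C@@H]1[C@@H](CO[Si](c3ccccc3)(c3ccccc3)C(C)(C)C)[C@]1(C)COS(=O)(=O)C(F)(F)F
F12 | step 4 | racemic (1R*,5R*,6R*)-6-{[(tert-butyldiphenylsilyl)oxy]methyl}-1-methyl-3-oxabicyclo[3.1.0]hexan-2-one, written as both enantiomers | O=C1OC[C@@H]2[C@@H](CO[Si](c3ccccc3)(c3ccccc3)C(C)(C)C)[C@]12C.O=C1OC[C@H]2[C@H](CO[Si](c3ccccc3)(c3ccccc3)C(C)(C)C)[C@@]12C
F13 | step 4 | (1R,2R,3R)-2-{[(tert-butyldiphenylsilyl)oxy]methyl}-3-(hydroxymethyl)-1-methyl-N-[(1S)-1-phenylethyl]cyclopropane-1-carboxamide | OC[C@@H]1[C@@H](CO[Si](c2ccccc2)(c2ccccc2)C(C)(C)C)[C@]1(C)C(=O)N[C@@H](C)c3ccccc3
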